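**Plan**

1. Guaiane numbering is used throughout: C1=C10 is the ring-fusion alkene (methyl C14 on C10), C4 carries methyl C15, C5 is the ring-fusion CH, C7 carries C11(CH3)2OH and C8 carries the ester oxygen.
2. Retrosynthesis cuts the ester C–O bond, then the C11–OH bond (alkene hydration), then the C7–C8 bond of the seven-membered ring by a retro carbonyl-ene reaction. This works because O–C8–C7–C11 is a homoallylic-alcohol (isopulegol-type) array inside the ring, and the cis C1=C10 bond holds C9 and C5 on the same side, so the precursor is an open aldehyde with a prenyl group on C5.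
3. Further cuts: C1=C10 with C5–H back to a conjugated diene (1,4-hydrogenation), C1–C10 (alkenyl–alkenyl coupling), C5–C6 (enolate prenylation), and the cyclopentane back to (S)-pulegone (Favorskii ring contraction, then ozonolytic C=C cleavage).
4. Forward order: cyclopentane first, then the two side chains, then the seven-membered ring by ene closure, then hydration and esterification.
5. Stereochemistry: C4 comes from (S)-pulegone. C5 and the C1=C10 geometry are set together in the chromium-catalysed 1,4-hydrogenation (hydrogen delivered anti to the C4 methyl, diene termini forced cis). C7 and C8 come from a chair-like ene transition state controlled by C5. The (E)-alkene comes with the acid.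

Key step: step 10

Assumption: compounds 3, 4, 6 and 7 are used as epimer mixtures at the ring carbon that becomes C5, because this centre is made planar in step 5 and set again in step 8.

**Route**

Step 1
Reactants: 1 (S)-(−)-pulegone
Product: 3 methyl (2S)-2-methyl-5-(propan-2-ylidene)cyclopentane-1-carboxylate, via pulegone dibromide 2 (not isolated)
Conditions: Br2, Et2O, 0 °C; then NaOMe, MeOH, reflux
Reagents that add atoms: bromine, BrBr (atoms only in 2); sodium methoxide, [Na+].[O-]C
Why: Bromine adds across the enone double bond and methoxide then effects a Favorskii rearrangement (cyclopropanone, ring opening, loss of the second bromide) that contracts the ring to the cyclopentane without touching the methyl-bearing stereocentre.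

Step 2
Reactants: 3 methyl (2S)-2-methyl-5-(propan-2-ylidene)cyclopentane-1-carboxylate
Product: 4 methyl (2S)-2-methyl-5-oxocyclopentane-1-carboxylate
Conditions: O3, CH2Cl2/MeOH, −78 °C; then Me2S, −78 °C to rt
Reagents that add atoms: ozone, [O-][O+]=O
Why: Ozonolysis (Criegee cleavage, reductive work-up) of the tetrasubstituted alkene should give the β-keto ester directly, the carbonyl oxide residing on the acetone fragment and being trapped by methanol.

Step 3
Reactants: 4 methyl (2S)-2-methyl-5-oxocyclopentane-1-carboxylate; 5 prenyl bromide (1-bromo-3-methylbut-2-ene)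
Product: 6 methyl (2S)-2-methyl-1-(3-methylbut-2-en-1-yl)-5-oxocyclopentane-1-carboxylate
Conditions: K2CO3, acetone, reflux
Reagents that add atoms: none
Why: C-Alkylation of the stabilised β-keto ester enolate with an allylic bromide attaches C6–C7=C11 to the future C5; the quaternary centre formed is destroyed later.

Step 4
Reactants: 6 methyl (2S)-2-methyl-1-(3-methylbut-2-en-1-yl)-5-oxocyclopentane-1-carboxylate
Product: 7 (3S)-3-methyl-2-(3-methylbut-2-en-1-yl)cyclopentan-1-one
Conditions: LiCl, H2O (2 equiv), DMSO, 150 °C
Reagents that add atoms: none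
Why: Krapcho dealkoxycarbonylation (chloride attack on the methyl ester, decarboxylation of the β-keto carboxylate) removes the activating ester without affecting the prenyl alkene or the non-enolisable C4 centre.

Step 5
Reactants: 7 (3S)-3-methyl-2-(3-methylbut-2-en-1-yl)cyclopentan-1-one
Product: 8 (3S)-3-methyl-2-(3-methylbut-2-en-1-yl)cyclopent-1-en-1-yl trifluoromethanesulfonate
Conditions: Tf2O, 2,6-di-tert-butyl-4-methylpyridine, CH2Cl2, 0 °C to rt
Reagents that add atoms: triflic anhydride, O=S(=O)(OS(=O)(=O)C(F)(F)F)C(F)(F)F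
Why: Enol triflate formation with triflic anhydride and a hindered pyridine is under thermodynamic control and should favour the more substituted enol triflate toward the prenyl-bearing carbon, while the buffered medium spares the prenyl alkene.

Step 6
Reactants: 9 ethyl but-2-ynoate
Product: 10 ethyl (2Z)-3-(4,4,5,5-tetramethyl-1,3,2-dioxaborolan-2-yl)but-2-enoate
Conditions: B2pin2, CuCl (3 mol %), Xantphos (3 mol %), NaOt-Bu (6 mol %), MeOH (2 equiv), THF, rt
Reagents that add atoms: bis(pinacolato)diboron, CC1(C)OB(OC1(C)C)B1OC(C)(C)C(C)(C)O1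
Why: Copper-catalysed β-borylation of an ynoate with protonation of the α-copper species is a syn addition of boron and hydrogen and gives the β-boryl enoate regio- and stereoselectively.

Step 7
Reactants: 8 (3S)-3-methyl-2-(3-methylbut-2-en-1-yl)cyclopent-1-en-1-yl trifluoromethanesulfonate; 10 ethyl (2Z)-3-(4,4,5,5-tetramethyl-1,3,2-dioxaborolan-2-yl)but-2-enoate
Product: 11 ethyl (2E)-3-[(3S)-3-methyl-2-(3-methylbut-2-en-1-yl)cyclopent-1-en-1-yl]but-2-enoate
Conditions: Pd(dppf)Cl2 (5 mol %), K3PO4 (3 equiv), 1,4-dioxane/H2O, 60 °C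
Reagents that add atoms: none
Why: Suzuki–Miyaura coupling of an alkenyl triflate with an alkenyl boronate forms the C1–C10 bond with retention at both partners and gives the 2,4-dienoate.

Step 8
Reactants: 11 ethyl (2E)-3-[(3S)-3-methyl-2-(3-methylbut-2-en-1-yl)cyclopent-1-en-1-yl]but-2-enoate
Product: 12 ethyl (3Z)-3-[(2S,3S)-3-methyl-2-(3-methylbut-2-en-1-yl)cyclopentylidene]butanoate
Conditions: (η6-naphthalene)Cr(CO)3 (20 mol %), H2 (70 atm), THF, 45 °C
Reagents that add atoms: none
Why: (Arene)Cr(CO)3-catalysed 1,4-hydrogenation of a conjugated diene (the sorbate-to-(Z)-3-hexenoate type) runs only through the η4-s-cis diene complex, so hydrogen goes to C9 and C5 from the chromium face anti to the C4 methyl, giving the C1=C10 alkene with C9 cis to C5 and the prenyl group cis to the methyl, while the isolated prenyl alkene is left alone.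

Step 9
Reactants: 12 ethyl (3Z)-3-[(2S,3S)-3-methyl-2-(3-methylbut-2-en-1-yl)cyclopentylidene]butanoate
Product: 13 (3Z)-3-[(2S,3S)-3-methyl-2-(3-methylbut-2-en-1-yl)cyclopentylidene]butanal
Conditions: DIBAL-H (1.1 equiv), CH2Cl2, −78 °C; aqueous Rochelle salt
Reagents that add atoms: none
Why: Partial ester reduction with DIBAL-H at −78 °C stops at the aluminium hemiacetal and should give the β,γ-unsaturated aldehyde, which is used crude to avoid migration of the double bond into conjugation.

Step 10
Reactants: 13 (3Z)-3-[(2S,3S)-3-methyl-2-(3-methylbut-2-en-1-yl)cyclopentylidene]butanal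
Product: 14 (3S,3aS,5R,6S)-3,8-dimethyl-5-(prop-1-en-2-yl)-1,2,3,3a,4,5,6,7-octahydroazulen-6-ol
Conditions: Me2AlCl (1.5 equiv), CH2Cl2 (0.01 M), −78 to −20 °C; aqueous Rochelle salt
Reagents that add atoms: none
Why: Me2AlCl binds the aldehyde oxygen, and the activated C8 is attacked by C7, the less substituted carbon of the prenyl alkene, while an allylic methyl hydrogen passes to oxygen in a concerted, asynchronous type-I carbonyl-ene reaction that leaves isopropenyl on C7 and the aluminium alkoxide on C8. The closest known reactions are the Lewis-acid cyclisation of citronellal to isopulegol and the aldehyde–olefin cyclisations used for hydroazulenols; here the same O–C8–C7–C11 array is closed one ring size larger. The seven-membered ring closes in a 7-exo-trig sense at the carbonyl (C=O and the ene double bond both exocyclic to the new ring), helped by the cis C1=C10 bond that already holds C9 and C5 on one side. C7 is controlled by C5 through a chair-like cycloheptene transition state in which the C5–C4 bond is pseudo-equatorial (fixed by the cyclopentane) and the prenyl-derived group is equatorial, which puts H7 cis to H5; C8 is set in the same transition state with the aluminium-bound oxygen equatorial and therefore trans to the isopropenyl group. The step needs chemoselectivity for the prenyl alkene (the tetrasubstituted alkene could only reach C8 through a three- or four-membered array), regioselectivity for C7 over C11 (Markovnikov, seven- against eight-membered ring) and 7,8-trans diastereoselectivity (all-equatorial chair, reinforced by the bulk on aluminium); the methylaluminium reagent also scavenges protons so that neither alkene migrates.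

Step 11
Reactants: 14 (3S,3aS,5R,6S)-3,8-dimethyl-5-(prop-1-en-2-yl)-1,2,3,3a,4,5,6,7-octahydroazulen-6-ol
Product: 15 (3S,3aS,5S,6S)-5-(2-hydroxypropan-2-yl)-3,8-dimethyl-1,2,3,3a,4,5,6,7-octahydroazulen-6-ol
Conditions: Co(acac)2 (20 mol %), PhSiH3 (2.5 equiv), O2 (1 atm), THF, rt
Reagents that add atoms: dioxygen, O=O
Why: Mukaiyama hydration (hydrogen-atom transfer from a cobalt hydride, trapping by O2, reduction of the peroxide) adds water in the Markovnikov sense to the 1,1-disubstituted alkene, which should react much faster than the hindered tetrasubstituted ring alkene; no stereocentre is formed.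

Step 12
Reactants: 15 (3S,3aS,5S,6S)-5-(2-hydroxypropan-2-yl)-3,8-dimethyl-1,2,3,3a,4,5,6,7-octahydroazulen-6-ol; 16 (E)-4-acetoxycinnamic acid
Product: 17 (3S,3aS,5S,6S)-5-(2-hydroxypropan-2-yl)-3,8-dimethyl-1,2,3,3a,4,5,6,7-octahydroazulen-6-yl (2E)-3-(4-acetoxyphenyl)prop-2-enoate
Conditions: DCC (1.5 equiv), DMAP (0.2 equiv), CH2Cl2, 0 °C to rt
Reagents that add atoms: none
Why: Steglich esterification acylates the secondary C8 alcohol selectively because the tertiary C11 alcohol is too hindered for the acylpyridinium intermediate, and the (E)-alkene of the acid is retained.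

Step 13
Reactants: 17 (3S,3aS,5S,6S)-5-(2-hydroxypropan-2-yl)-3,8-dimethyl-1,2,3,3a,4,5,6,7-octahydroazulen-6-yl (2E)-3-(4-acetoxyphenyl)prop-2-enoate
Product: 18 (3S,3aS,5S,6S)-5-(2-hydroxypropan-2-yl)-3,8-dimethyl-1,2,3,3a,4,5,6,7-octahydroazulen-6-yl (2E)-3-(4-hydroxyphenyl)prop-2-enoate
Conditions: K2CO3 (0.5 equiv), MeOH, 0 °C
Reagents that add atoms: none
Why: Base-catalysed methanolysis (transesterification) should cleave the aryl acetate far faster than the hindered secondary alkyl cinnamate and so release the phenol.

**Compound list**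

1 | (S)-(−)-pulegone, (5S)-5-methyl-2-(propan-2-ylidene)cyclohexan-1-one | C[C@H]1CCC(=C(C)C)C(=O)C1 | starting material
2 | pulegone dibromide, (5S)-2-bromo-2-(2-bromopropan-2-yl)-5-methylcyclohexan-1-one | C[C@H]1CCC(Br)(C(C)(C)Br)C(=O)C1 | intermediate
3 | methyl (2S)-2-methyl-5-(propan-2-ylidene)cyclopentane-1-carboxylate (C1 epimers) | C[C@H]1CCC(=C(C)C)C1C(=O)OC | intermediate
4 | methyl (2S)-2-methyl-5-oxocyclopentane-1-carboxylate (C1 epimers) | C[C@H]1CCC(=O)C1C(=O)OC | intermediate
5 | prenyl bromide, 1-bromo-3-methylbut-2-ene | CC(C)=CCBr | starting material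
6 | methyl (2S)-2-methyl-1-(3-methylbut-2-en-1-yl)-5-oxocyclopentane-1-carboxylate (C1 epimers) | C[C@H]1CCC(=O)C1(CC=C(C)C)C(=O)OC | intermediate
7 | (3S)-3-methyl-2-(3-methylbut-2-en-1-yl)cyclopentan-1-one (C2 epimers) | C[C@H]1CCC(=O)C1CC=C(C)C | intermediate
8 | (3S)-3-methyl-2-(3-methylbut-2-en-1-yl)cyclopent-1-en-1-yl trifluoromethanesulfonate | C[C@H]1CCC(OS(=O)(=O)C(F)(F)F)=C1CC=C(C)C | intermediate
9 | ethyl but-2-ynoate | CC#CC(=O)OCC | starting material
10 | ethyl (2Z)-3-(4,4,5,5-tetramethyl-1,3,2-dioxaborolan-2-yl)but-2-enoate | C/C(B1OC(C)(C)C(C)(C)O1)=C\C(=O)OCC | intermediate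
11 | ethyl (2E)-3-[(3S)-3-methyl-2-(3-methylbut-2-en-1-yl)cyclopent-1-en-1-yl]but-2-enoate | CCOC(=O)/C=C(\C)C1=C(CC=C(C)C)[C@@H](C)CC1 | intermediate
12 | ethyl (3Z)-3-[(2S,3S)-3-methyl-2-(3-methylbut-2-en-1-yl)cyclopentylidene]butanoate | CCOC(=O)C/C(C)=C1/CC[C@H](C)[C@@H]1CC=C(C)C | intermediate
13 | (3Z)-3-[(2S,3S)-3-methyl-2-(3-methylbut-2-en-1-yl)cyclopentylidene]butanal | O=CC/C(C)=C1/CC[C@H](C)[C@@H]1CC=C(C)C | intermediate
14 | (3S,3aS,5R,6S)-3,8-dimethyl-5-(prop-1-en-2-yl)-1,2,3,3a,4,5,6,7-octahydroazulen-6-ol | CC1=C2CC[C@H](C)[C@@H]2C[C@H](C(C)=C)[C@@H](O)C1 | intermediate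
15 | (3S,3aS,5S,6S)-5-(2-hydroxypropan-2-yl)-3,8-dimethyl-1,2,3,3a,4,5,6,7-octahydroazulen-6-ol | CC1=C2CC[C@H](C)[C@@H]2C[C@H](C(C)(C)O)[C@@H](O)C1 | intermediate
16 | (E)-4-acetoxycinnamic acid | CC(=O)Oc1ccc(/C=C/C(=O)O)cc1 | starting material
17 | (3S,3aS,5S,6S)-5-(2-hydroxypropan-2-yl)-3,8-dimethyl-1,2,3,3a,4,5,6,7-octahydroazulen-6-yl (2E)-3-(4-acetoxyphenyl)prop-2-enoate | CC1=C2CC[C@H](C)[C@@H]2C[C@H](C(C)(C)O)[C@@H](OC(=O)/C=C/c2ccc(OC(C)=O)cc2)C1 | intermediate
18 | (3S,3aS,5S,6S)-5-(2-hydroxypropan-2-yl)-3,8-dimethyl-1,2,3,3a,4,5,6,7-octahydroazulen-6-yl (2E)-3-(4-hydroxyphenyl)prop-2-enoate | CC1=C2CC[C@H](C)[C@@H]2C[C@H](C(C)(C)O)[C@@H](OC(=O)/C=C/c2ccc(O)cc2)C1 | target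

**Step count and risks**

Total steps: 13. Longest linear sequence: 12 (steps 1–5 and 7–13; step 6 is a one-step side branch).

Steps most likely to fail:

1. Step 10 (ene closure). The seven-membered closure may be slow, which would allow migration of the β,γ-double bond into conjugation, oligomerisation, methyl transfer from aluminium to the aldehyde, or poor facial selectivity at C7/C8. The fallback sets out from ester 12 and returns at 14. Riley oxidation (SeO2 catalytic, t-BuOOH, CH2Cl2) of the (E)-methyl of the prenyl group should give the allylic alcohol F1. An Appel reaction (CBr4, PPh3) should give the allylic bromide F2, and DIBAL-H at −78 °C the bromo aldehyde F3. An intramolecular Nozaki–Hiyama–Kishi allylation (CrCl2, THF, high dilution) would then close the C7–C8 bond by γ-attack of the allylchromium on the aldehyde, giving the isopropenyl group and the anti alcohol of 14 through a closed chair transition state.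

2. Step 8 (1,4-hydrogenation). The fully substituted diene, which carries an inward-pointing substituent on C5, may fail to reach the planar s-cis η4 geometry on chromium, or the catalyst may discriminate poorly between the diene faces. The fallback sets out from triflate 8 and returns at 14; it postpones the hydrogenation until the diene is locked cisoid in the seven-membered ring. Stille coupling of 8 with (Z)-3-(tributylstannyl)but-2-en-1-ol should give the (Z)-dienol F4, and MnO2 the (Z)-dienal F5. A Me2AlCl-promoted carbonyl-ene closure of the neral-to-isopiperitenol type would give the ring dienol F6; since only the remote C4 centre is present at this stage, the C7/C8 diastereomers may have to be separated. Chromium-catalysed 1,4-hydrogenation of the ring-held cisoid diene of F6 would then add hydrogen to C9 and C5 and give 14.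

3. Step 5 (enol triflate). Deprotonation may occur at the unsubstituted α-CH2 instead, giving the regioisomeric triflate, which after coupling and hydrogenation would carry the wrong alkene geometry and no control at C5; acid-induced reaction of the prenyl alkene is the second concern. The fallback sets out from ketone 7 and returns at 8. Equilibrating silylation (TMSCl, NaI, Et3N, MeCN) should give the more substituted silyl enol ether F7, which can be purified from its regioisomer. Cleavage with MeLi regenerates the tetrasubstituted lithium enolate regiospecifically, and PhNTf2 traps it as 8.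

**Further compounds**

F1 | step 10 | ethyl (3Z)-3-[(2S,3S)-2-[(2E)-4-hydroxy-3-methylbut-2-en-1-yl]-3-methylcyclopentylidene]butanoate | CCOC(=O)C/C(C)=C1/CC[C@H](C)[C@@H]1C/C=C(\C)CO
F2 | step 10 | ethyl (3Z)-3-[(2S,3S)-2-[(2E)-4-bromo-3-methylbut-2-en-1-yl]-3-methylcyclopentylidene]butanoate | CCOC(=O)C/C(C)=C1/CC[C@H](C)[C@@H]1C/C=C(\C)CBr
F3 | step 10 | (3Z)-3-[(2S,3S)-2-[(2E)-4-bromo-3-methylbut-2-en-1-yl]-3-methylcyclopentylidene]butanal | O=CC/C(C)=C1/CC[C@H](C)[C@@H]1C/C=C(\C)CBr
F4 | step 8 | (2Z)-3-[(3S)-3-methyl-2-(3-methylbut-2-en-1-yl)cyclopent-1-en-1-yl]but-2-en-1-ol | OC/C=C(/C)C1=C(CC=C(C)C)[C@@H](C)CC1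
F5 | step 8 | (2Z)-3-[(3S)-3-methyl-2-(3-methylbut-2-en-1-yl)cyclopent-1-en-1-yl]but-2-enal | O=C/C=C(/C)C1=C(CC=C(C)C)[C@@H](C)CC1
F6 | step 8 | (3S,5R,6S)-3,8-dimethyl-5-(prop-1-en-2-yl)-1,2,3,4,5,6-hexahydroazulen-6-ol | CC1=C[C@H](O)[C@@H](C(C)=C)CC2=C1CC[C@@H]2C
F7 | step 5 | trimethyl{[(3S)-3-methyl-2-(3-methylbut-2-en-1-yl)cyclopent-1-en-1-yl]oxy}silane | C[C@H]1CCC(O[Si](C)(C)C)=C1CC=C(C)C
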